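**Retrosynthetic overview**

1. Feature: in benzaldehyde numbering (C1 formyl, C2 side chain, C3 OH, C4 OMe, C5 H, C6 OH) the single benzene ring carries oxygen on C4 and C6 (meta to each other), a carboxyl-derived carbon on C1 and the alkyl chain on C2. This is the pattern of a 6-alkyl-2,4-dihydroxybenzoate formed by folding a linear 3,5,7-tricarbonyl chain; the C3 hydroxyl, para to C6-OH, lies outside it and is added late by phenol oxidation.
2. Target 20 ⇒ hydroxymethylquinone 18 ⇒ salicyl alcohol 17 (C3-O by para-selective phenol oxidation, formyl by alcohol oxidation) ⇒ acetonide-masked salicyl alcohol 14 (silyl-to-acetyl exchange) ⇒ benzodioxinone 11.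
3. 11 ⇒ diketo-dioxinone 9 by C1-C2 aldol condensation and aromatisation. This is the only ring-forming event of the route (the benzene ring); the dioxinone ring is bought and the acetonide of step 8 is a protecting group.
4. 9 ⇒ keto-dioxinone 7 (from dioxinone 4 and acetyl chloride 5) plus Weinreb amide 3 (from (R)-3-hydroxytetradecanoic acid 1, which supplies the undecyl chain and the only stereocentre).

Key step: step 5

Remark on the chemistry: ring atoms are given in the benzaldehyde numbering above, and chain atoms of 9 are primed (C1' next to the dioxinone, C6' the silyloxy carbon). A free side-chain hydroxyl ortho to a C1 carbonyl would close to a dihydroisocoumarin or a lactol, and the acetate would not survive alkaline persulfate. The silyl-to-acetyl exchange is therefore run on an acetonide-masked salicyl alcohol, and the para oxygen is introduced with (KSO3)2NO at pH 6.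

**Route**

Step 1
Reactants: 1 (3R)-3-hydroxytetradecanoic acid
Product: 2 (3R)-3-hydroxy-N-methoxy-N-methyltetradecanamide
Conditions: MeNH(OMe)·HCl, EDC·HCl, HOBt, N-methylmorpholine, CH2Cl2, 0 °C to rt
Reagents that add atoms: N,O-dimethylhydroxylamine hydrochloride, CNOC.Cl
Why: Carbodiimide/HOBt amide coupling (Weinreb amide formation) should proceed on the unprotected β-hydroxy acid because the amine outcompetes the secondary alcohol for the active ester, and the stereocentre is not involved.

Step 2
Reactants: 2 (3R)-3-hydroxy-N-methoxy-N-methyltetradecanamide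
Product: 3 (3R)-3-[(tert-butyldimethylsilyl)oxy]-N-methoxy-N-methyltetradecanamide
Conditions: TBSCl, imidazole, DMF, rt
Reagents that add atoms: tert-butyldimethylsilyl chloride, CC(C)(C)[Si](C)(C)Cl
Why: Imidazole-promoted silylation of the secondary alcohol leaves the C-O bond intact (retention) and gives a β-silyloxy group that is a poor leaving group in the enolate chemistry that follows.

Step 3
Reactants: 4 2,2,6-trimethyl-4H-1,3-dioxin-4-one; 5 acetyl chloride
Product: 7 2,2-dimethyl-6-(2-oxopropyl)-4H-1,3-dioxin-4-one, via lithium dienolate 6 (not isolated)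
Conditions: LiN(SiMe3)2, THF, −78 °C; then AcCl (0.5 equiv), −78 °C; 1 M HCl quench
Reagents that add atoms: none
Why: Kinetic γ-deprotonation of the vinylogous ester gives dienolate 6, which should undergo C-acylation at the γ-carbon (vinylogous Claisen acylation), half an equivalent of acid chloride being used because the more acidic product consumes a second equivalent of 6.

Step 4
Reactants: 7 2,2-dimethyl-6-(2-oxopropyl)-4H-1,3-dioxin-4-one; 3 (3R)-3-[(tert-butyldimethylsilyl)oxy]-N-methoxy-N-methyltetradecanamide
Product: 9 6-[(6R)-6-[(tert-butyldimethylsilyl)oxy]-2,4-dioxoheptadecyl]-2,2-dimethyl-4H-1,3-dioxin-4-one, via dilithium dianion 8 (not isolated)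
Conditions: 7 (2.2 equiv), LiN(iPr)2 (4.4 equiv), THF, −78 °C; then 3, −78 to −30 °C; 1 M HCl to pH 3; crude 9 used directly
Reagents that add atoms: none
Why: Claisen-type acylation of a 1,3-dicarbonyl dianion: 8 should react at its terminal, most basic carbon with the N-methoxy-N-methyl amide, which stops the addition at the ketone level until the acidic quench, and the stereocentre is untouched.

Step 5
Reactants: 9 6-[(6R)-6-[(tert-butyldimethylsilyl)oxy]-2,4-dioxoheptadecyl]-2,2-dimethyl-4H-1,3-dioxin-4-one
Product: 11 5-[(2R)-2-[(tert-butyldimethylsilyl)oxy]tridecyl]-7-hydroxy-2,2-dimethyl-4H-1,3-benzodioxin-4-one, via aldol adduct 10 (not isolated)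
Conditions: Et3N (10 equiv), CH2Cl2, rt
Reagents that add atoms: none
Why: Triethylamine removes a proton from the C1' methylene between the dioxinone and the C2' ketone to give the extended dienolate, whose α-carbon (dioxinone C5, future ring C1) adds to the distal C4' ketone (future ring C2) to give aldol adduct 10; loss of water and enolisation of the C2' ketone (future C4-OH) then aromatise the ring. The closest known reaction type is the amine-mediated biomimetic aldol aromatisation of diketo-dioxinones to isopropylidene-protected β-resorcylates, the laboratory counterpart of orsellinate-type polyketide folding. The benzene ring is closed in a favoured 6-exo-trig aldol (enolexo with respect to the dioxinone enolate), and no stereocentre is created because the transient carbinol carbon becomes aromatic. The step needs C-cyclisation at C1-C2 and not O-cyclisation to a 4-pyranone, Claisen-type closure onto the carboxyl carbon, or E1cB loss of the β-silyloxy group: the carboxyl carbon is locked in the dioxinone ring, where it is a poor electrophile, C5 is the only carbon nucleophile that reaches C4' through a six-membered transition state, the 1,3-diketone is held as its enolate so that C5' is not deprotonated, and the non-acidic amine medium disfavours dehydrative pyranone formation. The C6' stereocentre bears only a silyl ether and is not enolisable, so it should pass unchanged.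

Step 6
Reactants: 11 5-[(2R)-2-[(tert-butyldimethylsilyl)oxy]tridecyl]-7-hydroxy-2,2-dimethyl-4H-1,3-benzodioxin-4-one
Product: 12 5-[(2R)-2-[(tert-butyldimethylsilyl)oxy]tridecyl]-7-methoxy-2,2-dimethyl-4H-1,3-benzodioxin-4-one
Conditions: MeI, K2CO3, acetone, 50 °C
Reagents that add atoms: iodomethane, CI
Why: Williamson O-methylation of the only free hydroxyl (the C4 phenol) should be clean because the silyl ether and the benzodioxinone are inert to carbonate in acetone.

Step 7
Reactants: 12 5-[(2R)-2-[(tert-butyldimethylsilyl)oxy]tridecyl]-7-methoxy-2,2-dimethyl-4H-1,3-benzodioxin-4-one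
Product: 13 3-[(2R)-2-[(tert-butyldimethylsilyl)oxy]tridecyl]-2-(hydroxymethyl)-5-methoxyphenol
Conditions: LiAlH4, THF, 0 °C; then Na2SO4·10H2O
Reagents that add atoms: none
Why: Hydride reduction of the aryl ester carbon with loss of the acetone unit should give the salicyl alcohol, an oxidation level at which C1's carbon can no longer lactonise or form a lactol with the side-chain oxygen, while the silyl and methyl ethers are stable to LiAlH4 at 0 °C.

Step 8
Reactants: 13 3-[(2R)-2-[(tert-butyldimethylsilyl)oxy]tridecyl]-2-(hydroxymethyl)-5-methoxyphenol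
Product: 14 tert-butyl{[(2R)-1-(7-methoxy-2,2-dimethyl-4H-1,3-benzodioxin-5-yl)tridecan-2-yl]oxy}dimethylsilane
Conditions: 2,2-dimethoxypropane, PPTS (cat.), acetone, rt
Reagents that add atoms: 2,2-dimethoxypropane, COC(C)(C)OC
Why: Acid-catalysed transketalisation should close the six-membered isopropylidene acetal across the phenol and the benzylic alcohol, masking both at once under conditions mild enough to keep the secondary silyl ether.

Step 9
Reactants: 14 tert-butyl{[(2R)-1-(7-methoxy-2,2-dimethyl-4H-1,3-benzodioxin-5-yl)tridecan-2-yl]oxy}dimethylsilane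
Product: 15 (2R)-1-(7-methoxy-2,2-dimethyl-4H-1,3-benzodioxin-5-yl)tridecan-2-ol
Conditions: Bu4NF, THF, rt; water work-up
Reagents that add atoms: none
Why: Fluoride-induced Si-O cleavage frees the secondary alcohol with retention, since the C-O bond is not broken, and the acetal is inert to fluoride; with C1's carbon held as an acetal the free hydroxyl has no carbonyl to cyclise onto.

Step 10
Reactants: 15 (2R)-1-(7-methoxy-2,2-dimethyl-4H-1,3-benzodioxin-5-yl)tridecan-2-ol
Product: 16 (2R)-1-(7-methoxy-2,2-dimethyl-4H-1,3-benzodioxin-5-yl)tridecan-2-yl acetate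
Conditions: Ac2O, pyridine, DMAP (cat.), CH2Cl2, rt
Reagents that add atoms: acetic anhydride, CC(=O)OC(C)=O
Why: DMAP-catalysed acylation of the single free hydroxyl installs the acetate of the target with retention at the carbinol carbon.

Step 11
Reactants: 16 (2R)-1-(7-methoxy-2,2-dimethyl-4H-1,3-benzodioxin-5-yl)tridecan-2-yl acetate
Product: 17 (2R)-1-[3-hydroxy-2-(hydroxymethyl)-5-methoxyphenyl]tridecan-2-yl acetate
Conditions: AcOH/THF/H2O (3:1:1), rt to 35 °C, dilute
Reagents that add atoms: none
Why: Mild aqueous-acid hydrolysis of the phenol/benzyl isopropylidene acetal should release both hydroxyls while the secondary acetate is stable to aqueous acetic acid, and the water-rich medium returns any benzylic cation to the alcohol.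

Step 12
Reactants: 17 (2R)-1-[3-hydroxy-2-(hydroxymethyl)-5-methoxyphenyl]tridecan-2-yl acetate
Product: 18 (2R)-1-[2-(hydroxymethyl)-5-methoxy-3,6-dioxocyclohexa-1,4-dien-1-yl]tridecan-2-yl acetate
Conditions: (KSO3)2NO (2.5 equiv), aq. KH2PO4 (pH 6), acetone/H2O, 0 °C to rt
Reagents that add atoms: potassium nitrosodisulfonate (Fremy's salt), [K+].[K+].[O]N(S(=O)(=O)[O-])S(=O)(=O)[O-]
Why: Teuber oxidation: two equivalents of the nitroxyl radical convert an electron-rich, non-chelated phenol with a free para position into the para-benzoquinone, so the oxygen should enter at C3 (para to C6-OH) and not at C5, and the near-neutral buffer leaves the acetate untouched.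

Step 13
Reactants: 18 (2R)-1-[2-(hydroxymethyl)-5-methoxy-3,6-dioxocyclohexa-1,4-dien-1-yl]tridecan-2-yl acetate
Product: 20 (2R)-1-(2-formyl-3,6-dihydroxy-5-methoxyphenyl)tridecan-2-yl acetate, via formylquinone 19 (not isolated)
Conditions: Dess–Martin periodinane, CH2Cl2, 0 °C to rt; then aq. Na2S2O4, EtOAc, rt, under argon
Reagents that add atoms: none
Why: Dess–Martin oxidation of the primary quinonyl carbinol should give formylquinone 19, which dithionite reduces without isolation (two-electron quinone-to-hydroquinone reduction) to the hydrogen-bonded dihydroxybenzaldehyde, neither reagent touching the acetate or the stereocentre.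

**Compound list**

1 | (3R)-3-hydroxytetradecanoic acid | CCCCCCCCCCC[C@H](CC(=O)O)O | starting material
2 | (3R)-3-hydroxy-N-methoxy-N-methyltetradecanamide | CCCCCCCCCCC[C@H](CC(=O)N(C)OC)O | intermediate
3 | (3R)-3-[(tert-butyldimethylsilyl)oxy]-N-methoxy-N-methyltetradecanamide | CCCCCCCCCCC[C@H](CC(=O)N(C)OC)O[Si](C)(C)C(C)(C)C | intermediate
4 | 2,2,6-trimethyl-4H-1,3-dioxin-4-one | CC1=CC(=O)OC(C)(C)O1 | starting material
5 | acetyl chloride | CC(=O)Cl | starting material
6 | lithium 2,2-dimethyl-6-methylidene-6H-1,3-dioxin-4-olate (lithium dienolate of 4) | [Li+].[O-]C1=CC(=C)OC(C)(C)O1 | intermediate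
7 | 2,2-dimethyl-6-(2-oxopropyl)-4H-1,3-dioxin-4-one | CC(=O)CC1=CC(=O)OC(C)(C)O1 | intermediate
8 | dilithium 2,2-dimethyl-6-(2-oxidoprop-2-en-1-ylidene)-6H-1,3-dioxin-4-olate (dianion of 7) | [Li+].[Li+].C=C([O-])C=C1C=C([O-])OC(C)(C)O1 | intermediate
9 | 6-[(6R)-6-[(tert-butyldimethylsilyl)oxy]-2,4-dioxoheptadecyl]-2,2-dimethyl-4H-1,3-dioxin-4-one | CCCCCCCCCCC[C@H](CC(=O)CC(=O)CC1=CC(=O)OC(C)(C)O1)O[Si](C)(C)C(C)(C)C | intermediate
10 | 5-[(2R)-2-[(tert-butyldimethylsilyl)oxy]tridecyl]-5-hydroxy-2,2-dimethyl-5,6-dihydro-4H-1,3-benzodioxine-4,7(8H)-dione (aldol adduct, both C5 epimers) | CCCCCCCCCCC[C@H](CC1(O)CC(=O)CC2=C1C(=O)OC(C)(C)O2)O[Si](C)(C)C(C)(C)C | intermediate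
11 | 5-[(2R)-2-[(tert-butyldimethylsilyl)oxy]tridecyl]-7-hydroxy-2,2-dimethyl-4H-1,3-benzodioxin-4-one | CCCCCCCCCCC[C@H](Cc1cc(O)cc2OC(C)(C)OC(=O)c12)O[Si](C)(C)C(C)(C)C | intermediate
12 | 5-[(2R)-2-[(tert-butyldimethylsilyl)oxy]tridecyl]-7-methoxy-2,2-dimethyl-4H-1,3-benzodioxin-4-one | CCCCCCCCCCC[C@H](Cc1cc(OC)cc2OC(C)(C)OC(=O)c12)O[Si](C)(C)C(C)(C)C | intermediate
13 | 3-[(2R)-2-[(tert-butyldimethylsilyl)oxy]tridecyl]-2-(hydroxymethyl)-5-methoxyphenol | CCCCCCCCCCC[C@H](Cc1cc(OC)cc(O)c1CO)O[Si](C)(C)C(C)(C)C | intermediate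
14 | tert-butyl{[(2R)-1-(7-methoxy-2,2-dimethyl-4H-1,3-benzodioxin-5-yl)tridecan-2-yl]oxy}dimethylsilane | CCCCCCCCCCC[C@H](Cc1cc(OC)cc2OC(C)(C)OCc12)O[Si](C)(C)C(C)(C)C | intermediate
15 | (2R)-1-(7-methoxy-2,2-dimethyl-4H-1,3-benzodioxin-5-yl)tridecan-2-ol | CCCCCCCCCCC[C@H](Cc1cc(OC)cc2OC(C)(C)OCc12)O | intermediate
16 | (2R)-1-(7-methoxy-2,2-dimethyl-4H-1,3-benzodioxin-5-yl)tridecan-2-yl acetate | CCCCCCCCCCC[C@H](Cc1cc(OC)cc2OC(C)(C)OCc12)OC(C)=O | intermediate
17 | (2R)-1-[3-hydroxy-2-(hydroxymethyl)-5-methoxyphenyl]tridecan-2-yl acetate | CCCCCCCCCCC[C@H](Cc1cc(OC)cc(O)c1CO)OC(C)=O | intermediate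
18 | (2R)-1-[2-(hydroxymethyl)-5-methoxy-3,6-dioxocyclohexa-1,4-dien-1-yl]tridecan-2-yl acetate | CCCCCCCCCCC[C@H](CC1=C(CO)C(=O)C=C(OC)C1=O)OC(C)=O | intermediate
19 | (2R)-1-(2-formyl-5-methoxy-3,6-dioxocyclohexa-1,4-dien-1-yl)tridecan-2-yl acetate | CCCCCCCCCCC[C@H](CC1=C(C=O)C(=O)C=C(OC)C1=O)OC(C)=O | intermediate
20 | (2R)-1-(2-formyl-3,6-dihydroxy-5-methoxyphenyl)tridecan-2-yl acetate | CCCCCCCCCCC[C@H](Cc1c(O)c(OC)cc(O)c1C=O)OC(C)=O | target

**Step count and risks**

Total step count: 13. Longest linear sequence: 12 steps (steps 1, 2 and 4 to 13 from acid 1); step 3 is a one-step side branch from dioxinone 4.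

The three steps most likely to fail:

Step 5. What may go wrong: the folded chain closes through oxygen (dehydrative 4-pyranone formation), or an enolate on the C5' side expels the silyloxy group, so that carbocyclisation is outrun. The fallback sets out from 9 and comes back at 13, and cyclises the unmasked polyketide ester instead of the dioxinone. Heating 9 in toluene with methanol at 110 °C should release acetone by retro-[4+2] cleavage and trap the acylketene as methyl (9R)-9-[(tert-butyldimethylsilyl)oxy]-3,5,7-trioxoicosanoate F1. F1 is cyclised under the classical carbonate conditions for 3,5,7-triketo esters (K2CO3, MeOH/CH2Cl2, rt, then dilute HCl) to methyl 2,4-dihydroxy-6-[(2R)-2-[(tert-butyldimethylsilyl)oxy]tridecyl]benzoate F2. The non-chelated 4-hydroxyl is methylated selectively (MeI 1.05 equiv, K2CO3, acetone) to methyl 2-hydroxy-4-methoxy-6-[(2R)-2-[(tert-butyldimethylsilyl)oxy]tridecyl]benzoate F3, and LiAlH4 in THF at 0 °C reduces the ester to 13.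

Step 12. What may go wrong: radical attack at the ortho position C5 or oxidative degradation of the o-hydroxybenzyl alcohol unit, or slow two-phase reaction of the lipophilic phenol while the radical reagent decays. The fallback sets out from 17 and comes back at 18, and replaces the radical oxidation by a two-electron oxidation in homogeneous organic solution. PhI(OAc)2 (2.2 equiv, a trivalent iodine reagent) in methanol at 0 °C should effect para-methoxylation and a second oxidation to the para-quinone monoketal (2R)-1-[2-(hydroxymethyl)-5,6,6-trimethoxy-3-oxocyclohexa-1,4-dien-1-yl]tridecan-2-yl acetate F4, which aqueous oxalic acid in THF hydrolyses to 18.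

Step 13. What may go wrong: decay of the electrophilic formylquinone (hydration, conjugate addition of sulfur nucleophiles, self-condensation) before or during the reduction, or sluggish oxidation of the electron-poor carbinol. The fallback sets out from 18 and comes back at 20, and forms the aldehyde at the hydroquinone oxidation level, so that no formylquinone appears.
- Aqueous Na2S2O4 reduces 18 to (2R)-1-[3,6-dihydroxy-2-(hydroxymethyl)-5-methoxyphenyl]tridecan-2-yl acetate F5.
- Et3SiCl and imidazole in DMF silylate all three hydroxyls to give (2R)-1-[5-methoxy-3,6-bis(triethylsilyloxy)-2-(triethylsilyloxymethyl)phenyl]tridecan-2-yl acetate F6.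
- Swern conditions ((COCl)2, DMSO, CH2Cl2, −78 to −30 °C, then Et3N) should convert the primary benzylic triethylsilyl ether directly into the aldehyde while the aryl silyl ethers stay, giving (2R)-1-[2-formyl-5-methoxy-3,6-bis(triethylsilyloxy)phenyl]tridecan-2-yl acetate F7.
- HF·pyridine in THF/pyridine at 0 °C removes the two aryl silyl groups to give 20.

**Further compounds**

F1 | step 5 | methyl (9R)-9-[(tert-butyldimethylsilyl)oxy]-3,5,7-trioxoicosanoate | CCCCCCCCCCC[C@H](CC(=O)CC(=O)CC(=O)CC(=O)OC)O[Si](C)(C)C(C)(C)C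
F2 | step 5 | methyl 2,4-dihydroxy-6-[(2R)-2-[(tert-butyldimethylsilyl)oxy]tridecyl]benzoate | CCCCCCCCCCC[C@H](Cc1cc(O)cc(O)c1C(=O)OC)O[Si](C)(C)C(C)(C)C
F3 | step 5 | methyl 2-hydroxy-4-methoxy-6-[(2R)-2-[(tert-butyldimethylsilyl)oxy]tridecyl]benzoate | CCCCCCCCCCC[C@H](Cc1cc(OC)cc(O)c1C(=O)OC)O[Si](C)(C)C(C)(C)C
F4 | step 12 | (2R)-1-[2-(hydroxymethyl)-5,6,6-trimethoxy-3-oxocyclohexa-1,4-dien-1-yl]tridecan-2-yl acetate | CCCCCCCCCCC[C@H](CC1=C(CO)C(=O)C=C(OC)C1(OC)OC)OC(C)=O
F5 | step 13 | (2R)-1-[3,6-dihydroxy-2-(hydroxymethyl)-5-methoxyphenyl]tridecan-2-yl acetate | CCCCCCCCCCC[C@H](Cc1c(O)c(OC)cc(O)c1CO)OC(C)=O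
F6 | step 13 | (2R)-1-[5-methoxy-3,6-bis(triethylsilyloxy)-2-(triethylsilyloxymethyl)phenyl]tridecan-2-yl acetate | CCCCCCCCCCC[C@H](Cc1c(O[Si](CC)(CC)CC)c(OC)cc(O[Si](CC)(CC)CC)c1CO[Si](CC)(CC)CC)OC(C)=O
F7 | step 13 | (2R)-1-[2-formyl-5-methoxy-3,6-bis(triethylsilyloxy)phenyl]tridecan-2-yl acetate | CCCCCCCCCCC[C@H](Cc1c(O[Si](CC)(CC)CC)c(OC)cc(O[Si](CC)(CC)CC)c1C=O)OC(C)=O
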